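The numbers of this flask come from no measurement, and the outcome is calculated.

Amounts first: J and G go in at equal charge in every set-up, and we want to know how much of that charge has paired into L.E.

in all of them: G 1.00 equiv
- Friday's: J 0.23 M; one stirred flow tank at steady state, fed with the mixture as stated, mean residence time 125 h
- Saturday's: J 0.23 M; one stirred flow tank at steady state, fed with the mixture as stated, mean residence time 25 h
- Sunday's: J 0.23 M; a closed flask charged with all of it at once and left for 25 h; time 25 h
- Tuesday's: J 0.23 M (fed, over 12.5 h); a stirred flask in which J is dosed at a steady rate over 12.5 h without added volume, worked up at 25 h; time 25 h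

    J → L (k1 = 5.8 × 10⁻⁴ min⁻¹)
    G → E (k2 = 4.6 × 10⁻⁴ min⁻¹)
    L + E → L.E (k3 = 0.0013 M⁻¹ min⁻¹)
    J ⇌ D (K4 = 30, k4 = 0.0012 min⁻¹)
    G + L.E ⇌ G.L.E, settled at all times (K5 = 1.6 M⁻¹)

- the set-up with the highest amount of L.E at the outlet or at the end, in percent of the J put in ("none" if the first two lie within 2 percentage points) (Friday's / Saturday's / Sunday's / Tuesday's / none)
- amount of L.E at the outlet or at the end, in percent of the J put in, Friday's
- amount of L.E at the outlet or at the end, in percent of the J put in, Saturday's
- amount of L.E at the outlet or at the end, in percent of the J put in, Sunday's
- amount of L.E at the outlet or at the end, in percent of the J put in, Tuesday's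

- what is said of L.E includes G.L.E
- the stated concentrations are those of everything mixed, before any reaction; amounts are the same in each set-up
- the feed brings no volume worth counting
- run time (Sunday's): 25 h

We measure the meeting of L and E by the pairing time T, the reciprocal of the rate constant of L + E → L.E times the charge of J: 55.7 h. Against it we set the half-life of each first-order step taken alone, its way back not counted, and we count how many of each fit into the two times in use.

| Step | Time | Count in 25 h | Count in 125 h |
|---|---|---|---|
| J → L | 19.9 h | 1.26 | 6.28 |
| J → D | 9.63 h | 2.60 | 13.0 |
| G → E | 25.1 h | 0.996 | 4.98 |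
| D → J | 289 h | 0.0865 | 0.433 |
| L + E, T | 55.7 h | 0.449 | 2.24 |

Reading down, J has two exits, and the faster is J → D, so L receives a share s = 32.6 % of the J that leaves by these two steps. The D → J row counts 0.0865 in the shorter time, so D returns little there. The last row holds the longest of the forward times, and its count n is a Damköhler number.

For a steady tank with G and J at equal charge this gives a rule. Let l and e be the shares of the charge that the first-order steps alone turn into L and E. The share y of L.E leaving then obeys y = n(l − y)(e − y), neglecting G held in G.L.E. For Friday's tank, l = 35.4 % and e = 77.5 %, so y = 20.0 %. For Saturday's tank, l = 24.4 % and e = 40.8 %, so y = 3.50 %.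

Sunday's flask has Saturday's n, but the share of G turned into E, reckoned by G → E alone, climbs from nothing to 49.8 %. We take half of that and count L at s throughout, which gives 3.64 %. Tuesday's dosing delays the average J by a quarter of the run, and we take that share off, leaving 2.73 %. We therefore expect Friday's to lead.

The forecast gives Friday's, with 19.8 %, 3.5 %, 3.2 % and 2.4 % for Friday's, Saturday's, Sunday's and Tuesday's in turn, holding that “only the 125 h residence time gives L and E enough time to build up and couple”.

The simulation gives Friday's, with 19.8 %, 3.48 %, 2.91 % and 2.20 % in the same order, so our figures for Sunday's and Tuesday's flasks ran high. With J ⇌ D struck out of Saturday's tank, l becomes 46.5 %, and the same n gives 6.25 %; the simulation of that tank gives 6.19 %. Sunday's flask is far from rest at 25 h: at 250 h, where n is 4.49, its L.E stands at 37.9 %, and the L.E of Tuesday's flask, from 2.20 %, stands at 37.6 % at 250 h.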